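All runs stem from a simulated flask on assumed constants, and the scatter is random.

Count, for each molecule past first product, the reagent it took beyond its first addition, and hold that count against each run.

common to all: substrate 0.61 M
- east: reagent 0.90 equiv; run made earlier
- north-west: reagent 1.4 equiv; run made earlier
- flask: reagent 1.80 equiv; time 1.0 h

| run | time / min | substrate / % | first product / % |
|---|---|---|---|
| east | 15.0 | 53.6 | 39.1 |
| east | 30.0 | 40.9 | 46.5 |
| east | 40.0 | 38.1 | 47.1 |
| east | 60.0 | 35.6 | 48.4 |
| east | 80.0 | 34.8 | 48.7 |
| north-west | 6.00 | 60.3 | 34.6 |
| north-west | 10.0 | 47.6 | 42.9 |
| north-west | 20.0 | 30.2 | 49.8 |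
| north-west | 40.0 | 21.3 | 49.6 |
| north-west | 80.0 | 17.2 | 48.5 |

(each reading ± 0.5 percentage points)

- how much substrate there is at 1.0 h, in percent of the substrate charged
- how much first product there is at 1.0 h, in percent of the substrate charged
- how much bis adduct there is at 1.0 h, in percent of the substrate charged
- how much tris adduct there is at 1.0 h, in percent of the substrate charged

- steps thought possible: reagent + first product -> bis adduct; tris adduct -> side product; reagent + bis adduct -> tris adduct; reagent + tris adduct -> tetra adduct; substrate + reagent -> first product

- I called the gap the share of the charge found neither as c(substrate) nor as c(first product), and in the east run, where c(substrate) moved from 35.6% to 34.8% over the last two readings, it stood at 16.5%.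
- I counted the 0.90 equiv of reagent, the limiting reagent there, as consumed, took off one reagent per substrate converted and divided the rest by the gap, which gave 1.50.
- The same sum on the north-west run gave 1.67, a reading that ran high if reagent remained, since c(substrate) was still falling; this depth, the reagent taken beyond the first addition per molecule past first product, counts one for bis adduct and two for tris adduct or the side product formed from it.
- Your hunch, the forecast, was substrate 10%, first product 43%, bis adduct 15% and tris adduct 28%, with the remark “Side product cannot be separated from tris, because both carry three reagent equivalents.”
- I took your substrate and first product and went round twice: consuming the whole 1.80 equiv demanded a depth of 1.91, higher than either run gave, so I put 1.67 back in, which left 6.39% of the reagent charged and placed 31.5% at the tris level, tris adduct and side product together, a sum my balance did not divide.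

The flask gave substrate 9.99%, first product 43.8%, bis adduct 12.8% and tris adduct 0.0327%.

    reagent + first product → bis adduct (k = 9.80 × 10⁻⁴ M⁻¹ s⁻¹)
    tris adduct → side product (k = 0.0870 s⁻¹)
    reagent + bis adduct → tris adduct (k = 0.00350 M⁻¹ s⁻¹)
    reagent + tris adduct → tetra adduct (k = 4.00 × 10⁻⁴ M⁻¹ s⁻¹)
    substrate + reagent → first product (k = 0.00200 M⁻¹ s⁻¹)

With 5.7% of the reagent left in the flask at 1.00 h, the depth came to 1.72 against the 1.67 I carried, which put 33.5% at the tris level, of which the flask held 33.3% as side product. In this flask the largest single effect on tris adduct was the path to side product: the same flask without that path held 27.7% tris adduct. In the neighbour with 0.15 M of substrate, where 42% of the reagent remained, the depth was 1.51, which gave 11.2% at the tris level, of which that neighbour held 11.1% as side product.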